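**Retrosynthetic overview**
- End game: target 16 ⇒ C3–Br (NBS on the free indole 15) ⇒ N–H (detosylation of 14) ⇒ C2–Cl (C2 lithiation, Cl+ transfer) ⇒ 4,7-dibromo-1-tosylindole 12 ⇒ indoline 11 (dehydrogenation).
- Feature used: C4 and C7 of the benzene ring both carry bromine, stand para to each other, and each adjoins a fusion carbon (C4 next to C3a, C7 next to C7a). This is the imprint of the two capped termini of a 1,6-diyne whose inner carbons become C3a and C7a.
- Key disconnection: C3a–C7a, C4–C5 and C6–C7 of 11 are cut together. This gives the bromoynamide/bromoalkyne diyne 8 (tether N1–C2–C3) and acetylene 9 (C5–C6).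
- Ring order: both rings arise in step 5. The five-membered ring closes first (oxidative coupling on Ru), and the benzene ring follows directly (acetylene insertion, reductive elimination).
- Precursor: 8 ⇐ double C(sp)–H bromination of diyne 7 ⇐ copper-free N-alkynylation of sulfonamide 3 with an alkynyliodonium salt ⇐ but-3-yn-1-amine + TsCl.

Key step: step 5

Remark: the target is planar and has no stereocentre or other stereogenic element, so it is achiral and no enantiocontrol is needed.

**Step 1**
Reactants: 1 but-3-yn-1-amine hydrochloride; 2 p-toluenesulfonyl chloride
Product: 3 N-(but-3-yn-1-yl)-4-methylbenzenesulfonamide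
Conditions: Et3N (2.5 equiv), CH2Cl2, 0 °C → rt
Reagents that add atoms: none
Why: N-sulfonylation of a primary amine is fast and clean in the cold, the extra base frees the amine from its salt, and the terminal alkyne is a spectator.

**Step 2**
Reactants: 3 N-(but-3-yn-1-yl)-4-methylbenzenesulfonamide; 4 phenyl[(trimethylsilyl)ethynyl]iodonium triflate
Product: 6 N-(but-3-yn-1-yl)-4-methyl-N-[(trimethylsilyl)ethynyl]benzenesulfonamide, via potassium sulfonamide salt 5 (not isolated)
Conditions: KHMDS (1.05 equiv), toluene, 0 °C; then 4 (1.2 equiv), 0 °C → rt
Reagents that add atoms: none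
Why: This is the N-alkynylation of a sulfonamide anion with an alkynyl(aryl)iodonium salt, in which nitrogen adds to the silyl-bearing carbon, iodobenzene leaves to give an alkylidene carbene and a fast 1,2-silyl shift delivers the ynamide; one equivalent of base removes only the far more acidic N–H, and the absence of copper spares the free C≡C–H the Cadiot–Chodkiewicz coupling that a Cu/bromoalkyne amidation would invite.

**Step 3**
Reactants: 6 N-(but-3-yn-1-yl)-4-methyl-N-[(trimethylsilyl)ethynyl]benzenesulfonamide
Product: 7 N-(but-3-yn-1-yl)-N-ethynyl-4-methylbenzenesulfonamide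
Conditions: K2CO3 (20 mol %), MeOH–THF, 0 °C → rt
Reagents that add atoms: none
Why: Base-catalysed methanolysis of the C(sp)–SiMe3 bond (protodesilylation) is a standard release of terminal N-sulfonyl ynamides, and both alkynes tolerate cold, weakly basic methanol.

**Step 4**
Reactants: 7 N-(but-3-yn-1-yl)-N-ethynyl-4-methylbenzenesulfonamide
Product: 8 N-(bromoethynyl)-N-(4-bromobut-3-yn-1-yl)-4-methylbenzenesulfonamide
Conditions: NBS (2.3 equiv), AgNO3 (20 mol %), dry acetone, rt, dark
Reagents that add atoms: N-bromosuccinimide, O=C1CCC(=O)N1Br
Why: Silver(I)-catalysed electrophilic bromination of terminal alkynes with NBS runs through silver acetylides under neutral conditions and is established for alkyl alkynes and terminal N-sulfonyl ynamides alike, while dry solvent and a short reaction time limit ynamide hydration, and 8 is kept cold and dark and used promptly.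

**Step 5**
Reactants: 8 N-(bromoethynyl)-N-(4-bromobut-3-yn-1-yl)-4-methylbenzenesulfonamide; 9 acetylene
Product: 11 4,7-dibromo-1-tosylindoline, via ruthenacyclopentadiene 10 (not isolated)
Conditions: Cp*RuCl(cod) (5 mol %), HC≡CH (1 atm), ClCH2CH2Cl, rt, 8 added by syringe pump
Reagents that add atoms: none
Why: Proposed new method: the closest known reaction types are the Cp*RuCl-catalysed [2+2+2] cycloaddition of 1,6-dihalodiynes with acetylene, which gives 1,4-dihalobenzenes, and the late-metal trimerisation of N-tethered ynamide diynes, which gives indolines; new is only that one halogen-capped alkyne is at the same time an ynamide. After cod has left, the two alkynes of 8 bind to the 14-electron Cp*RuCl fragment and couple oxidatively through their inner carbons, which makes C3a–C7a and closes the five-membered ring N1–C2–C3–C3a–C7a by an intramolecular, tether-enforced coupling to give ruthenacyclopentadiene 10 with ruthenium on both CBr carbons. Acetylene 9 then inserts into one Ru–C bond and reductive elimination from the seven-membered ruthenacycle closes the six-membered ring, so that C4–C5 and C6–C7 are formed and the bromines are left at C4 and C7 whichever Ru–C bond reacts first. The cycle runs between Ru(II) and Ru(IV) at a crowded Cp* centre that should prefer π-coordination of the alkyne to oxidative addition into C(sp)–Br, and the sulfonyl group tempers the ynamide enough for it to behave as an ordinary alkyne ligand. No stereocentre is created and the symmetric acetylene leaves no regiochemical question, so the only selectivity needed is capture of 10 by acetylene instead of by a second molecule of 8; the bromine caps make 8 a poor monoalkyne partner, and slow addition of 8 into an acetylene-saturated solution keeps the balance in favour of the cross-reaction.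

**Step 6**
Reactants: 11 4,7-dibromo-1-tosylindoline
Product: 12 4,7-dibromo-1-tosyl-1H-indole
Conditions: DDQ (2.5 equiv), PhCl, 130 °C
Reagents that add atoms: none
Why: DDQ dehydrogenation (hydride abstraction from the C2–C3 unit, then proton loss) is a known route from N-sulfonylindolines to N-sulfonylindoles driven by aromatisation, and the excess oxidant and heat that the deactivated ring calls for are tolerated by the aryl bromides and the sulfonamide.

**Step 7**
Reactants: 12 4,7-dibromo-1-tosyl-1H-indole
Product: 14 4,7-dibromo-2-chloro-1-tosyl-1H-indole, via 2-lithioindole 13 (not isolated)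
Conditions: LDA (1.15 equiv), THF, −78 °C; then C2Cl6 (1.3 equiv), −78 °C → rt
Reagents that add atoms: hexachloroethane, ClC(Cl)(Cl)C(Cl)(Cl)Cl
Why: This is a sulfonyl-directed C2 lithiation of an N-sulfonylindole followed by Cl+ transfer from hexachloroethane, in which the amide base avoids the Br–Li exchange an alkyllithium would cause and, at −78 °C, the C2–H acidified and directed by the sulfonyl group is removed in preference to C5–H or C6–H next to bromine and to the tosyl methyl group.

**Step 8**
Reactants: 14 4,7-dibromo-2-chloro-1-tosyl-1H-indole
Product: 15 4,7-dibromo-2-chloro-1H-indole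
Conditions: TBAF (1 M in THF, 2.5 equiv), THF, rt → 50 °C; pH 7 buffer
Reagents that add atoms: none
Why: Fluoride-induced N–S cleavage of N-tosylindoles (attack at sulfur, indolide as leaving group) is eased here by the three halogens and by the peri strain with C7–Br, leaves the C–Cl and C–Br bonds alone and avoids reducing conditions that would strip bromine, and 15 is carried on at once because 3-unsubstituted 2-chloroindoles are sensitive to acid and air.

**Step 9**
Reactants: 15 4,7-dibromo-2-chloro-1H-indole
Product: 16 3,4,7-tribromo-2-chloro-1H-indole
Conditions: NBS (1.0 equiv), DMF, 0 °C, dark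
Reagents that add atoms: N-bromosuccinimide, O=C1CCC(=O)N1Br
Why: Electrophilic aromatic substitution of a free (NH)-indole takes place at C3, the only open position of the pyrrole ring and far more nucleophilic than C5 or C6 of the dibrominated benzene ring, so one equivalent of NBS in the cold should stop at monobromination.

**Compound list**
1 | but-3-yn-1-amine hydrochloride | C#CCCN.Cl | starting material
2 | p-toluenesulfonyl chloride (TsCl) | Cc1ccc(cc1)S(Cl)(=O)=O | starting material
3 | N-(but-3-yn-1-yl)-4-methylbenzenesulfonamide | C#CCCNS(=O)(=O)c1ccc(C)cc1 | intermediate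
4 | phenyl[(trimethylsilyl)ethynyl]iodonium trifluoromethanesulfonate | C[Si](C)(C)C#C[I+]c1ccccc1.[O-]S(=O)(=O)C(F)(F)F | starting material
5 | potassium salt of 3, deprotonated at nitrogen (not isolated) | C#CCC[N-]S(=O)(=O)c1ccc(C)cc1.[K+] | intermediate
6 | N-(but-3-yn-1-yl)-4-methyl-N-[(trimethylsilyl)ethynyl]benzenesulfonamide | C#CCCN(C#C[Si](C)(C)C)S(=O)(=O)c1ccc(C)cc1 | intermediate
7 | N-(but-3-yn-1-yl)-N-ethynyl-4-methylbenzenesulfonamide | C#CCCN(C#C)S(=O)(=O)c1ccc(C)cc1 | intermediate
8 | N-(bromoethynyl)-N-(4-bromobut-3-yn-1-yl)-4-methylbenzenesulfonamide | BrC#CCCN(C#CBr)S(=O)(=O)c1ccc(C)cc1 | intermediate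
9 | acetylene | C#C | starting material
10 | Cp*(Cl)Ru ruthenacyclopentadiene fused to the N-tosylpyrrolidine ring, Ru bonded to both CBr carbons (not isolated; Cp* written σ-bonded in the SMILES) | BrC1=C2CCN(S(=O)(=O)c3ccc(C)cc3)C2=C(Br)[Ru]1(Cl)C1(C)C(C)=C(C)C(C)=C1C | intermediate
11 | 4,7-dibromo-1-tosylindoline (4,7-dibromo-1-(4-methylphenylsulfonyl)-2,3-dihydro-1H-indole) | Brc1ccc(Br)c2c1CCN2S(=O)(=O)c1ccc(C)cc1 | intermediate
12 | 4,7-dibromo-1-tosyl-1H-indole | Brc1ccc(Br)c2c1ccn2S(=O)(=O)c1ccc(C)cc1 | intermediate
13 | 4,7-dibromo-2-lithio-1-tosyl-1H-indole (not isolated) | [Li]c1cc2c(Br)ccc(Br)c2n1S(=O)(=O)c1ccc(C)cc1 | intermediate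
14 | 4,7-dibromo-2-chloro-1-tosyl-1H-indole | Clc1cc2c(Br)ccc(Br)c2n1S(=O)(=O)c1ccc(C)cc1 | intermediate
15 | 4,7-dibromo-2-chloro-1H-indole | Clc1cc2c(Br)ccc(Br)c2[nH]1 | intermediate
16 | 3,4,7-tribromo-2-chloro-1H-indole | Clc1[nH]c2c(Br)ccc(Br)c2c1Br | target

Total step count: 9
Longest linear sequence: 9 steps (1 → 16)

**Steps most likely to fail**

1. **Step 5 (goes beyond known chemistry).**
 - Risk: the polarised bromoynamide may engage ruthenium in ways other than oxidative coupling, such as a halide shift to a vinylidene, catalyst poisoning or oligomerisation. The diyne may also dimerise faster than the metallacycle captures acetylene.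
 - Fallback: it gives up the cyclotrimerisation and uses known chemistry only. It sets out from TsCl 2, the only route compound it keeps, and comes back at 12, so step 6 is also bypassed.
 - A Bartoli indole synthesis treats commercial 1,4-dibromo-2-nitrobenzene with vinylmagnesium bromide (3 equiv, THF, −40 °C). The bromine ortho to the nitro group is the substituent this reaction needs. The product should be 4,7-dibromo-1H-indole F1.
 - Phase-transfer N-sulfonylation of F1 with 2 (50% aq NaOH, cat. Bu4NHSO4, toluene) then gives 12.

2. **Step 6.**
 - Risk: hydride abstraction may be too slow on an indoline deactivated by the sulfonyl group and two bromines. The material would then be recovered unchanged or would degrade on long heating.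
 - Fallback: it replaces hydride abstraction by a radical substitution and elimination pair. It sets out from 11 and comes back at 12.
 - Wohl–Ziegler bromination (NBS, AIBN, PhCF3, reflux) should attack the secondary benzylic C3–H, which is more reactive than the methyl group on the electron-poor tosyl ring. The product should be racemic 3,4,7-tribromo-1-tosylindoline F2.
 - E2 loss of HBr with DBU (toluene, rt → 60 °C) aromatises F2 to 12 and removes the transient stereocentre.

3. **Step 8.**
 - Risk: the freed 3-unsubstituted 2-chloroindole may be lost by self-condensation or hydrolysis towards the oxindole, either in warm basic fluoride or during purification.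
 - Fallback: it reverses the last two operations so that the sensitive compound is never formed. It sets out from 14 and comes back at 16.
 - Br2 in CH2Cl2 (rt → reflux, dark) brominates C3 of the N-sulfonylindole, a known electrophilic substitution of this class. The product should be 3,4,7-tribromo-2-chloro-1-tosyl-1H-indole F3.
 - TBAF in THF then cleaves the N–S bond of F3 to give 16 directly.

**Further compounds**
F1 | step 5 | 4,7-dibromo-1H-indole | Brc1ccc(Br)c2[nH]ccc12
F2 | step 6 | rac-3,4,7-tribromo-1-tosylindoline | BrC1CN(S(=O)(=O)c2ccc(C)cc2)c2c1c(Br)ccc2Br
F3 | step 8 | 3,4,7-tribromo-2-chloro-1-tosyl-1H-indole | Clc1c(Br)c2c(Br)ccc(Br)c2n1S(=O)(=O)c1ccc(C)cc1
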